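**Plan**

- Retrosynthetic cuts, in order: (a) the acetates, the O‑1/O‑2 acetal and the benzoate C7–O bond (back to a spiro‑epoxide); (b) the C3=C4 π bond, with SO2 re‑inserted between C3 and C4, which opens the cyclohexene to a thiepane 1,1‑dioxide; (c) C1–C7 (ketone plus chloromethyl carbenoid); (d) both C–S bonds (sulfide plus bis‑epoxide).
- Enabling feature: the isolated cis‑CH=CH (C3=C4) of the six‑membered ring is flanked on both sides by oxygenated sp3 carbons (C2, C5). Its two carbons can therefore be the former α‑CH2 groups of a seven‑membered cyclic sulfone (Ramberg–Bäcklund retron), whose chain C3–C2–C1–C6–C5–C4 is a 1,6‑dideoxyhexitol.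
- Forward order: D‑mannitol acetonide → L‑ido bis‑epoxide → thiepane (seven‑membered ring closed by two C–S bonds) → O‑protection and desymmetrisation → ketone at the future C1 → spiro‑epoxide → sulfone → ring contraction to the cyclohexene → benzoate, acetal tie, acetates, deprotection.
- Stereochemistry: C5, C6 and C2 are C2, C3 and C5 of D‑mannitol (C2 and C5 inverted on epoxide formation). Quaternary C1 arises by carbenoid attack anti to the two flanking cis oxygens. O‑2 is told from O‑5 because only the O‑2 PMB ether has a free cis hydroxyl (on C1) with which to form an acetal.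

Key step: step 10

Remark on numbering: the cyclohexene is numbered as in the target, [(1S,2S,5S,6R)‑5,6‑diacetoxy‑1,2‑dihydroxycyclohex‑3‑en‑1‑yl]methyl benzoate (C1 quaternary, C7 its CH2). Thiepanes are numbered S1, C2–C7, with thiepane C3, C4, C5, C6 becoming cyclohexene C2, C1, C6, C5. PMB = 4‑methoxybenzyl, TBS = tert‑butyldimethylsilyl.

**Step 1**
Reactants: 1 3,4‑O‑isopropylidene‑D‑mannitol
Product: 3 1,6‑di‑O‑benzoyl‑3,4‑O‑isopropylidene‑2,5‑di‑O‑methanesulfonyl‑D‑mannitol, via dibenzoate 2 (not isolated)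
Conditions: BzCl (2.05 equiv), pyridine–CH2Cl2, −40 → −15 °C; then MsCl (3 equiv), 0 °C → rt
Reagents that add atoms: benzoyl chloride O=C(Cl)c1ccccc1; methanesulfonyl chloride CS(=O)(=O)Cl
Why: The two primary hydroxyls should be acylated far faster than the secondary ones at low temperature, and the remaining C2/C5 hydroxyls are then sulfonylated in the same flask (selective acylation, then mesylation; no stereocenter touched).

**Step 2**
Reactants: 3 1,6‑di‑O‑benzoyl‑3,4‑O‑isopropylidene‑2,5‑di‑O‑methanesulfonyl‑D‑mannitol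
Product: 4 1,2:5,6‑dianhydro‑3,4‑O‑isopropylidene‑L‑iditol
Conditions: K2CO3, MeOH–CH2Cl2, 0 °C → rt
Reagents that add atoms: none
Why: Methanolysis of the benzoates frees the primary alkoxides, which displace the neighbouring mesylates intramolecularly (3‑exo‑tet SN2), so C2 and C5 are inverted and the D‑manno chain becomes the C2‑symmetric L‑ido bis‑epoxide.

**Step 3**
Reactants: 4 1,2:5,6‑dianhydro‑3,4‑O‑isopropylidene‑L‑iditol
Product: 6 1,6‑dideoxy‑1,6‑epithio‑3,4‑O‑isopropylidene‑L‑iditol, via epoxy thiolate 5 (not isolated)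
Conditions: Na2S·9H2O (1.1 equiv), EtOH, reflux
Reagents that add atoms: sodium sulfide [Na+].[Na+].[S-2]
Why: Sulfide opens one terminal epoxide at its CH2 and thiolate 5 should open the second one again at the CH2 terminus (7‑endo‑tet), the 6‑exo mode being disfavoured by the trans‑fused dioxolane; this is the known thiepane synthesis from 3,4‑O‑protected hexitol bis‑epoxides, and no stereocenter is touched.

**Step 4**
Reactants: 6 1,6‑dideoxy‑1,6‑epithio‑3,4‑O‑isopropylidene‑L‑iditol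
Product: 7 1,6‑dideoxy‑1,6‑epithio‑3,4‑O‑isopropylidene‑2,5‑bis‑O‑(4‑methoxybenzyl)‑L‑iditol
Conditions: NaH, PMBCl, Bu4NI (cat.), DMF, 0 °C → rt
Reagents that add atoms: 4‑methoxybenzyl chloride COc1ccc(CCl)cc1
Why: Williamson etherification of the two equivalent secondary alkoxides should give base‑stable ethers that later survive the strongly basic ring contraction and can be removed oxidatively.

**Step 5**
Reactants: 7 1,6‑dideoxy‑1,6‑epithio‑3,4‑O‑isopropylidene‑2,5‑bis‑O‑(4‑methoxybenzyl)‑L‑iditol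
Product: 8 1,6‑dideoxy‑1,6‑epithio‑2,5‑bis‑O‑(4‑methoxybenzyl)‑L‑iditol
Conditions: AcOH–H2O (4:1), 45 °C
Reagents that add atoms: none
Why: The strained trans‑fused isopropylidene acetal should hydrolyse under mild acid that leaves PMB ethers and the sulfide intact (acetal hydrolysis).

**Step 6**
Reactants: 8 1,6‑dideoxy‑1,6‑epithio‑2,5‑bis‑O‑(4‑methoxybenzyl)‑L‑iditol
Product: 9 3‑O‑(tert‑butyldimethylsilyl)‑1,6‑dideoxy‑1,6‑epithio‑2,5‑bis‑O‑(4‑methoxybenzyl)‑L‑iditol
Conditions: TBSCl (1.1 equiv), imidazole, DMF, 0 °C → rt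
Reagents that add atoms: tert‑butyldimethylsilyl chloride CC(C)(C)[Si](C)(C)Cl
Why: The two hydroxyls are homotopic (C2 axis), so mono‑silylation can give only one constitutional isomer, and the second hydroxyl, then flanked by OTBS and OPMB, should react much more slowly (desymmetrising mono‑protection).

**Step 7**
Reactants: 9 3‑O‑(tert‑butyldimethylsilyl)‑1,6‑dideoxy‑1,6‑epithio‑2,5‑bis‑O‑(4‑methoxybenzyl)‑L‑iditol
Product: 10 5‑(tert‑butyldimethylsilyloxy)‑3,6‑bis(4‑methoxybenzyloxy)thiepan‑4‑one (O‑3 cis to O‑5; O‑6 trans to O‑5)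
Conditions: Dess–Martin periodinane, NaHCO3, CH2Cl2, 0 °C → rt
Reagents that add atoms: none
Why: Dess–Martin oxidation converts the remaining secondary alcohol into the ketone under neutral, non‑basic conditions that spare the sulfide and avoid β‑elimination or epimerisation at the two α‑alkoxy carbons.

**Step 8**
Reactants: 10 5‑(tert‑butyldimethylsilyloxy)‑3,6‑bis(4‑methoxybenzyloxy)thiepan‑4‑one
Product: 12 5‑(tert‑butyldimethylsilyloxy)‑3,6‑bis(4‑methoxybenzyloxy)thiepane‑4‑spiro‑2'‑oxirane (oxirane O cis to O‑3 and O‑5; O‑6 trans to O‑5), via chlorohydrin alkoxide 11 (not isolated)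
Conditions: ClCH2I (2 equiv), n‑BuLi (1.9 equiv, slow addition), THF, −78 °C; then → rt
Reagents that add atoms: chloroiodomethane ClCI
Why: Chloromethyllithium, formed by I/Li exchange, should add to the ketone faster than it enolises it, from the face opposite the cis‑disposed 3‑OPMB and 5‑OTBS groups (steric and polar Felkin–Anh control from both α‑carbons), and 3‑exo‑tet closure of alkoxide 11 then fixes the quaternary centre with its oxygen cis to O‑3 and O‑5 (carbenoid epoxidation of a ketone).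

**Step 9**
Reactants: 12 5‑(tert‑butyldimethylsilyloxy)‑3,6‑bis(4‑methoxybenzyloxy)thiepane‑4‑spiro‑2'‑oxirane
Product: 13 5‑(tert‑butyldimethylsilyloxy)‑3,6‑bis(4‑methoxybenzyloxy)thiepane‑4‑spiro‑2'‑oxirane 1,1‑dioxide
Conditions: mCPBA (2.3 equiv), NaHCO3, CH2Cl2, 0 °C → rt
Reagents that add atoms: 3‑chloroperoxybenzoic acid O=C(OO)c1cccc(Cl)c1
Why: Buffered peracid should oxidise the sulfide to the sulfone far faster than it touches the PMB ethers, the silyl ether or the epoxide (sulfide to sulfone oxidation).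

**Step 10**
Reactants: 13 5‑(tert‑butyldimethylsilyloxy)‑3,6‑bis(4‑methoxybenzyloxy)thiepane‑4‑spiro‑2'‑oxirane 1,1‑dioxide
Product: 16 6‑(tert‑butyldimethylsilyloxy)‑2,5‑bis(4‑methoxybenzyloxy)cyclohex‑3‑ene‑1‑spiro‑2'‑oxirane (oxirane O cis to O‑2 and O‑6; O‑5 trans to O‑6), via bromosulfone 14 (not isolated), via episulfone 15 (not isolated)
Conditions: KOH/Al2O3, CBr2F2, t‑BuOH–CH2Cl2, 0 °C → rt
Reagents that add atoms: none
Why: The sulfone is deprotonated at an α‑CH2 and the carbanion is brominated by CBr2F2 to 14; deprotonation at the α'‑CH2 and 1,3‑displacement of bromide give episulfone 15, which loses SO2 in a cheletropic step, so that C2 and C7 of the seven‑membered ring become the cis‑CH=CH unit of a six‑membered carbocycle. The closest known reaction type is the Ramberg–Bäcklund ring contraction of polyoxygenated thiepane 1,1‑dioxides to conduritol ethers. The only ring closure is the 3‑exo‑tet formation of the thiirane dioxide; the cyclohexene is what remains when its two C–S bonds break, and the ring enforces the Z geometry. No stereocenter is formed or destroyed: the four stereocenters lie β and γ to sulfur and are carried over unchanged. The step needs halogen transfer and 1,3‑elimination to outrun E1cB loss of the β‑PMB‑oxy groups and attack of the carbanion on the spiro‑epoxide; alkoxides are poor leaving groups, bromine transfer to the carbanion is very fast at 0 °C, and the substrate carries no ester, free hydroxyl or other base‑labile group.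

**Step 11**
Reactants: 16 6‑(tert‑butyldimethylsilyloxy)‑2,5‑bis(4‑methoxybenzyloxy)cyclohex‑3‑ene‑1‑spiro‑2'‑oxirane
Product: 17 [(1S,2S,5S,6R)‑6‑(tert‑butyldimethylsilyloxy)‑1‑hydroxy‑2,5‑bis(4‑methoxybenzyloxy)cyclohex‑3‑en‑1‑yl]methyl benzoate
Conditions: PhCO2H (3 equiv), Cs2CO3 (0.3 equiv), DMF, 80 °C
Reagents that add atoms: benzoic acid O=C(O)c1ccccc1
Why: Benzoate should open the 2,2‑disubstituted epoxide by SN2 attack at its unhindered CH2 terminus, which installs the primary benzoate and frees the tertiary hydroxyl without touching the quaternary stereocenter.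

**Step 12**
Reactants: 17 [(1S,2S,5S,6R)‑6‑(tert‑butyldimethylsilyloxy)‑1‑hydroxy‑2,5‑bis(4‑methoxybenzyloxy)cyclohex‑3‑en‑1‑yl]methyl benzoate
Product: 18 [6‑(tert‑butyldimethylsilyloxy)‑5‑hydroxy‑1,2‑O‑(4‑methoxybenzylidene)‑1,2‑dihydroxycyclohex‑3‑en‑1‑yl]methyl benzoate (ring configuration as in 17; acetal carbon unassigned)
Conditions: DDQ (2.4 equiv), 4 Å MS, CH2Cl2, 0 °C; then pH 7 buffer
Reagents that add atoms: none
Why: Benzylic hydride abstraction at each PMB ether gives an oxocarbenium ion; the one on O‑2 is trapped by the cis tertiary hydroxyl on C1 as a five‑membered 4‑methoxybenzylidene acetal (new acetal centre inconsequential), whereas the one on O‑5, which has only the silylated O‑6 as neighbour, is hydrolysed on work‑up to the free alcohol (oxidative PMB acetal formation and cleavage).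

**Step 13**
Reactants: 18 [6‑(tert‑butyldimethylsilyloxy)‑5‑hydroxy‑1,2‑O‑(4‑methoxybenzylidene)‑1,2‑dihydroxycyclohex‑3‑en‑1‑yl]methyl benzoate
Product: 19 [5,6‑dihydroxy‑1,2‑O‑(4‑methoxybenzylidene)‑1,2‑dihydroxycyclohex‑3‑en‑1‑yl]methyl benzoate
Conditions: HF·pyridine, pyridine–THF, 0 °C → rt
Reagents that add atoms: none
Why: Buffered fluoride desilylation should free O‑6 without the alkoxide conditions that could move the benzoate and without cleaving the acetal.

**Step 14**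
Reactants: 19 [5,6‑dihydroxy‑1,2‑O‑(4‑methoxybenzylidene)‑1,2‑dihydroxycyclohex‑3‑en‑1‑yl]methyl benzoate
Product: 20 [5,6‑diacetoxy‑1,2‑O‑(4‑methoxybenzylidene)‑1,2‑dihydroxycyclohex‑3‑en‑1‑yl]methyl benzoate
Conditions: Ac2O, pyridine, DMAP (cat.), CH2Cl2, 0 °C → rt
Reagents that add atoms: acetic anhydride CC(=O)OC(C)=O
Why: The only free hydroxyls are the secondary ones on C5 and C6, so standard acetylation should give the trans‑diacetate while O‑1 and O‑2 stay tied in the acetal.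

**Step 15**
Reactants: 20 [5,6‑diacetoxy‑1,2‑O‑(4‑methoxybenzylidene)‑1,2‑dihydroxycyclohex‑3‑en‑1‑yl]methyl benzoate
Product: 21 [(1S,2S,5S,6R)‑5,6‑diacetoxy‑1,2‑dihydroxycyclohex‑3‑en‑1‑yl]methyl benzoate (target)
Conditions: AcOH–H2O (4:1), 40 °C
Reagents that add atoms: none
Why: The electron‑rich benzylidene acetal should hydrolyse under mild aqueous acid that leaves the acetates, the benzoate and the allylic system unchanged and does not promote acyl migration.

**Compound list**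

1 | 3,4‑O‑isopropylidene‑D‑mannitol | OC[C@@H](O)[C@H]1OC(C)(C)O[C@@H]1[C@H](O)CO | starting material
2 | 1,6‑di‑O‑benzoyl‑3,4‑O‑isopropylidene‑D‑mannitol | O=C(OC[C@@H](O)[C@H]1OC(C)(C)O[C@@H]1[C@H](O)COC(=O)c1ccccc1)c1ccccc1 | intermediate (not isolated)
3 | 1,6‑di‑O‑benzoyl‑3,4‑O‑isopropylidene‑2,5‑di‑O‑methanesulfonyl‑D‑mannitol | O=C(OC[C@@H](OS(C)(=O)=O)[C@H]1OC(C)(C)O[C@@H]1[C@H](OS(C)(=O)=O)COC(=O)c1ccccc1)c1ccccc1 | intermediate
4 | 1,2:5,6‑dianhydro‑3,4‑O‑isopropylidene‑L‑iditol | C1O[C@@H]1[C@H]2OC(C)(C)O[C@@H]2[C@@H]3CO3 | intermediate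
5 | sodium 5,6‑anhydro‑3,4‑O‑isopropylidene‑1‑thio‑L‑iditol 1‑thiolate | [Na+].[S-]C[C@H](O)[C@H]1OC(C)(C)O[C@@H]1[C@@H]2CO2 | intermediate (not isolated)
6 | 1,6‑dideoxy‑1,6‑epithio‑3,4‑O‑isopropylidene‑L‑iditol | S1C[C@H](O)[C@H]2OC(C)(C)O[C@@H]2[C@@H](O)C1 | intermediate
7 | 1,6‑dideoxy‑1,6‑epithio‑3,4‑O‑isopropylidene‑2,5‑bis‑O‑(4‑methoxybenzyl)‑L‑iditol | S1C[C@H](OCc2ccc(OC)cc2)[C@H]3OC(C)(C)O[C@@H]3[C@@H](OCc4ccc(OC)cc4)C1 | intermediate
8 | 1,6‑dideoxy‑1,6‑epithio‑2,5‑bis‑O‑(4‑methoxybenzyl)‑L‑iditol | S1C[C@H](OCc2ccc(OC)cc2)[C@@H](O)[C@H](O)[C@@H](OCc3ccc(OC)cc3)C1 | intermediate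
9 | 3‑O‑(tert‑butyldimethylsilyl)‑1,6‑dideoxy‑1,6‑epithio‑2,5‑bis‑O‑(4‑methoxybenzyl)‑L‑iditol | S1C[C@H](OCc2ccc(OC)cc2)[C@@H](O[Si](C)(C)C(C)(C)C)[C@H](O)[C@@H](OCc3ccc(OC)cc3)C1 | intermediate
10 | 5‑(tert‑butyldimethylsilyloxy)‑3,6‑bis(4‑methoxybenzyloxy)thiepan‑4‑one (O‑3/O‑5 cis, O‑5/O‑6 trans) | S1C[C@H](OCc2ccc(OC)cc2)[C@@H](O[Si](C)(C)C(C)(C)C)C(=O)[C@@H](OCc3ccc(OC)cc3)C1 | intermediate
11 | lithium alkoxide of the 4‑(chloromethyl)thiepan‑4‑ol from 10 (O‑4 cis to O‑3 and O‑5) | S1C[C@H](OCc2ccc(OC)cc2)[C@@H](O[Si](C)(C)C(C)(C)C)[C@]([O-])(CCl)[C@@H](OCc3ccc(OC)cc3)C1.[Li+] | intermediate (not isolated)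
12 | 5‑(tert‑butyldimethylsilyloxy)‑3,6‑bis(4‑methoxybenzyloxy)thiepane‑4‑spiro‑2'‑oxirane (oxirane O cis to O‑3 and O‑5) | S1C[C@H](OCc2ccc(OC)cc2)[C@@H](O[Si](C)(C)C(C)(C)C)[C@]4(CO4)[C@@H](OCc3ccc(OC)cc3)C1 | intermediate
13 | 1,1‑dioxide of 12 | O=S1(=O)C[C@H](OCc2ccc(OC)cc2)[C@@H](O[Si](C)(C)C(C)(C)C)[C@]4(CO4)[C@@H](OCc3ccc(OC)cc3)C1 | intermediate
14 | 7‑bromo derivative of 13 (C–Br epimers) | O=S1(=O)C(Br)[C@H](OCc2ccc(OC)cc2)[C@@H](O[Si](C)(C)C(C)(C)C)[C@]4(CO4)[C@@H](OCc3ccc(OC)cc3)C1 | intermediate (not isolated)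
15 | episulfone (7‑thiabicyclo[4.1.0]heptane 7,7‑dioxide) from 14, cis‑fused, substituents as in 13 | O=S1(=O)C2[C@H](OCc3ccc(OC)cc3)[C@@H](O[Si](C)(C)C(C)(C)C)[C@]4(CO4)[C@@H](OCc5ccc(OC)cc5)C12 | intermediate (not isolated)
16 | 6‑(tert‑butyldimethylsilyloxy)‑2,5‑bis(4‑methoxybenzyloxy)cyclohex‑3‑ene‑1‑spiro‑2'‑oxirane (oxirane O cis to O‑2 and O‑6; O‑5 trans to O‑6) | COc1ccc(CO[C@H]2C=C[C@H](OCc3ccc(OC)cc3)[C@@]4(CO4)[C@@H]2O[Si](C)(C)C(C)(C)C)cc1 | intermediate
17 | [(1S,2S,5S,6R)‑6‑(tert‑butyldimethylsilyloxy)‑1‑hydroxy‑2,5‑bis(4‑methoxybenzyloxy)cyclohex‑3‑en‑1‑yl]methyl benzoate | COc1ccc(CO[C@H]2C=C[C@H](OCc3ccc(OC)cc3)[C@@](O)(COC(=O)c4ccccc4)[C@@H]2O[Si](C)(C)C(C)(C)C)cc1 | intermediate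
18 | 1,2‑O‑(4‑methoxybenzylidene) acetal with free 5‑OH and 6‑OTBS (ring configuration as in 17) | O[C@H]1C=C[C@@H]2OC(c3ccc(OC)cc3)O[C@]2(COC(=O)c4ccccc4)[C@@H]1O[Si](C)(C)C(C)(C)C | intermediate
19 | 5,6‑diol 1,2‑O‑(4‑methoxybenzylidene) acetal | O[C@H]1C=C[C@@H]2OC(c3ccc(OC)cc3)O[C@]2(COC(=O)c4ccccc4)[C@@H]1O | intermediate
20 | 5,6‑diacetate 1,2‑O‑(4‑methoxybenzylidene) acetal | CC(=O)O[C@H]1C=C[C@@H]2OC(c3ccc(OC)cc3)O[C@]2(COC(=O)c4ccccc4)[C@@H]1OC(C)=O | intermediate
21 | [(1S,2S,5S,6R)‑5,6‑diacetoxy‑1,2‑dihydroxycyclohex‑3‑en‑1‑yl]methyl benzoate | CC(=O)O[C@H]1C=C[C@H](O)[C@@](O)(COC(=O)c2ccccc2)[C@@H]1OC(C)=O | target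

**Totals and risks**

Total step count: 15. Longest linear sequence: 15 steps (fully linear from 1).

Steps most likely to fail:

1. Step 10 (ring contraction). The α‑sulfonyl carbanion may be diverted before halogen transfer, by intramolecular opening of the spiro‑epoxide or by β‑elimination of PMB oxide, or the silyl ether may be lost on the basic support. Fallback: setting out from 7, the sulfide is oxidised with mCPBA to the C2‑symmetric sulfone F4, and this simpler substrate, which carries neither epoxide nor silyl ether and is the closely precedented type, is ring‑contracted under the same KOH/Al2O3–CBr2F2 conditions to the conduritol B derivative F5. Aqueous acetic acid then gives the diol F6, mono‑silylation (TBSCl, imidazole) the silyl ether F7, and Dess–Martin oxidation the β,γ‑unsaturated ketone F8. Addition of chloromethyllithium at −78 °C, anti to the two flanking cis oxygens, returns to the route at 16.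

2. Step 8 (quaternary centre). The carbenoid may attack the flexible seven‑membered ketone on the wrong face, or enolisation may be followed by β‑elimination of thiolate or alkoxide. Fallback: setting out from 10, non‑basic methylenation (Zn, CH2Br2, TiCl4) gives the exocyclic alkene F1 and HF·pyridine the allylic alcohol F2. Excess buffered mCPBA then oxidises sulfur to the sulfone and epoxidises the alkene under direction of the 5‑hydroxyl, so the oxirane oxygen is delivered cis to O‑5, giving the epoxy alcohol F3. Re‑silylation (TBSOTf, 2,6‑lutidine) returns to the route at 13. Stereocontrol then rests on hydroxyl‑directed oxygen delivery and not on the facial bias of the ketone.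

3. Step 12 (telling O‑2 from O‑5). Discrimination of the two PMB ethers may be incomplete, or over‑oxidation may occur (acetal to hydroxy 4‑methoxybenzoate, allylic alcohol to enone). Fallback: setting out from 17, both PMB ethers are cleaved in a wet medium (ceric ammonium nitrate, MeCN–H2O, then brief aqueous acetic acid) to the triol F9. Its only cis‑vicinal diol (O‑1/O‑2) is tied as the acetonide F10 (2,2‑dimethoxypropane, PPTS). HF·pyridine then gives the diol F11, acetylation the diacetate F12, and aqueous acetic acid removes the acetonide, which returns to the route at 21.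

**Further compounds**

F1 | step 8 | 5‑(tert‑butyldimethylsilyloxy)‑3,6‑bis(4‑methoxybenzyloxy)‑4‑methylenethiepane | S1C[C@H](OCc2ccc(OC)cc2)[C@@H](O[Si](C)(C)C(C)(C)C)C(=C)[C@@H](OCc3ccc(OC)cc3)C1
F2 | step 8 | 3,6‑bis(4‑methoxybenzyloxy)‑4‑methylenethiepan‑5‑ol | S1C[C@H](OCc2ccc(OC)cc2)[C@@H](O)C(=C)[C@@H](OCc3ccc(OC)cc3)C1
F3 | step 8 | 5‑hydroxy‑3,6‑bis(4‑methoxybenzyloxy)thiepane‑4‑spiro‑2'‑oxirane 1,1‑dioxide (oxirane O cis to O‑5) | O=S1(=O)C[C@H](OCc2ccc(OC)cc2)[C@@H](O)[C@]4(CO4)[C@@H](OCc3ccc(OC)cc3)C1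
F4 | step 10 | 1,6‑dideoxy‑1,6‑epithio‑3,4‑O‑isopropylidene‑2,5‑bis‑O‑(4‑methoxybenzyl)‑L‑iditol S,S‑dioxide | O=S1(=O)C[C@H](OCc2ccc(OC)cc2)[C@H]3OC(C)(C)O[C@@H]3[C@@H](OCc4ccc(OC)cc4)C1
F5 | step 10 | 2,3‑O‑isopropylidene‑1,4‑bis‑O‑(4‑methoxybenzyl)conduritol B (all‑trans) | COc1ccc(CO[C@H]2C=C[C@H](OCc3ccc(OC)cc3)[C@H]4OC(C)(C)O[C@H]24)cc1
F6 | step 10 | 1,4‑bis‑O‑(4‑methoxybenzyl)conduritol B | COc1ccc(CO[C@H]2C=C[C@H](OCc3ccc(OC)cc3)[C@@H](O)[C@@H]2O)cc1
F7 | step 10 | 2‑O‑(tert‑butyldimethylsilyl)‑1,4‑bis‑O‑(4‑methoxybenzyl)conduritol B | COc1ccc(CO[C@H]2C=C[C@H](OCc3ccc(OC)cc3)[C@@H](O)[C@@H]2O[Si](C)(C)C(C)(C)C)cc1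
F8 | step 10 | 6‑(tert‑butyldimethylsilyloxy)‑2,5‑bis(4‑methoxybenzyloxy)cyclohex‑3‑en‑1‑one (O‑2/O‑6 cis, O‑5/O‑6 trans) | COc1ccc(CO[C@H]2C=C[C@H](OCc3ccc(OC)cc3)C(=O)[C@@H]2O[Si](C)(C)C(C)(C)C)cc1
F9 | step 12 | [6‑(tert‑butyldimethylsilyloxy)‑1,2,5‑trihydroxycyclohex‑3‑en‑1‑yl]methyl benzoate (configuration as in 17) | O[C@H]1C=C[C@H](O)[C@@](O)(COC(=O)c2ccccc2)[C@@H]1O[Si](C)(C)C(C)(C)C
F10 | step 12 | 1,2‑O‑isopropylidene derivative of F9 | O[C@H]1C=C[C@@H]2OC(C)(C)O[C@]2(COC(=O)c3ccccc3)[C@@H]1O[Si](C)(C)C(C)(C)C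
F11 | step 12 | 5,6‑diol 1,2‑O‑isopropylidene acetal | O[C@H]1C=C[C@@H]2OC(C)(C)O[C@]2(COC(=O)c3ccccc3)[C@@H]1O
F12 | step 12 | 5,6‑diacetate 1,2‑O‑isopropylidene acetal | CC(=O)O[C@H]1C=C[C@@H]2OC(C)(C)O[C@]2(COC(=O)c3ccccc3)[C@@H]1OC(C)=O
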